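**Amounts first.** Both flasks hold the same charge of starting material and differ in reagent, which is the limiting reagent in each.

common to all: starting material 0.047 M

|  | reagent | remark | time |
|---|---|---|---|
| Tuesday's | 0.015 M | run made earlier |  |
| Sunday's | 0.029 M | run made earlier |  |
| zeta | 0.0235 M |  | 15 d |
| epsilon | 0.0376 M |  | 15 d |

| run | time / d | double product / % | single product / % | starting material / % |
|---|---|---|---|---|
| Tuesday's | 0.625 | 0 | 5.2 | 94.0 |
| Tuesday's | 1.04 | 1.4 | 9.6 | 91.2 |
| Tuesday's | 1.67 | 0.7 | 11.9 | 87.7 |
| Tuesday's | 2.50 | 0.5 | 17.1 | 82.4 |
| Tuesday's | 5.00 | 1.1 | 22.7 | 75.6 |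
| Tuesday's | 8.00 | 0.5 | 25.3 | 71.8 |
| Sunday's | 1.25 | 1.1 | 18.2 | 80.4 |
| Sunday's | 2.50 | 1.8 | 27.6 | 69.9 |
| Sunday's | 4.00 | 1.2 | 35.1 | 61.9 |
| Sunday's | 5.00 | 2.1 | 39.9 | 57.8 |
| Sunday's | 6.00 | 1.6 | 42.1 | 54.7 |
| Sunday's | 8.00 | 2.3 | 45.4 | 50.8 |

(scatter of a reading: 0.5 percentage points)

- which of these holds the largest part of the starting material at the end of zeta (single product / double product / starting material)
- which of these holds the largest part of the starting material at the end of epsilon (single product / double product / starting material)
- double product at the end of epsilon, in percent of the starting material charged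

- a reading or a percentage of single product counts all its forms, free or not

**Reagent ceiling.** Taking one reagent per conversion, define the ceiling E as reagent charged over starting material charged 0.500: the largest fraction of starting material the reagent can convert. Starting material then stays at or above a floor of 1 − E. Both runs respect this: Tuesday's last reading is 71.8% against a floor of 68.1%, and Sunday's is 50.8% against 38.3%.

**The opposite outcome.** For single product to lead, more than 0.5 must convert, so E must exceed that value. Zeta's E is 0.500, exactly on the line, so this ceiling gives single product no lead in zeta. Epsilon's E is 0.800, so there time matters. Sunday's flask had already reached 45.4% single product against 50.8% starting material at 8.00 d, and epsilon has more reagent, 0.0376 M against 0.029 M, and a longer time, 15 d against 8.00 d, so single product should lead. Sunday's last reading puts double product at 4.82% of the two products; at epsilon's ceiling, this reckoning gives about 3.86%.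

**The forecast.** It names starting material for zeta and single product for epsilon, with double product at 5.5% (2.5% to 12%), above this reckoning. Of zeta it says: “This is close, but starting material leads.”

    starting material + reagent → single product (k = 0.00510 M⁻¹ min⁻¹)
    reagent → decomposition product (k = 1.10 × 10⁻⁶ min⁻¹)
    crystals ⇌ single product, rate k3*(cs3 - [single product]) while solid is left; crystals form when [single product] > cs3 (solubility = 0.760 mM, k = 0.00560 min⁻¹)
    reagent + single product → over-reaction product (k = 0.00520 M⁻¹ min⁻¹)
    reagent + single product → double product (k = 0.00590 M⁻¹ min⁻¹)

**The result.** Zeta ends with 54.7% starting material, above its floor of 50.0%, and 42.3% single product. Epsilon ends with 61.6% single product, 32.1% starting material and 3.32% double product. A neighbouring flask, epsilon with reagent cut to 0.015 M, has a ceiling of 0.319 and a floor of 68.1%, so E lies below 0.5. It ends with starting material leading, at 70%, against 28.1% single product.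

The readings come from a simulation with made-up constants; scatter was added.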